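Partner stands to starting material at 1.10 equivalents in the flask, so starting material is the limiting reagent, and this ledger follows its moles.

common to all: starting material 0.10 M

| flask | partner | protic impurity | temperature | remark | time |
|---|---|---|---|---|---|
| Monday's | 0.11 M | 2 mM | 5 °C | the very flask that is asked about, followed so far |  |
| Saturday's | 0.11 M | 1 mM | −10 °C | run made earlier |  |
| flask | 0.110 M | 2.00 mM | 5 °C |  | 10 h |

| run | time / min | target / % |
|---|---|---|
| Monday's | 80.0 | 14.5 |
| Monday's | 150 | 20.1 |
| Monday's | 240 | 23.0 |
| Monday's | 300 | 24.4 |
| Monday's | 360 | 25.3 |
| Saturday's | 3.00 | 0.1 |
| Saturday's | 6.00 | 0 |
| Saturday's | 12.0 | 0 |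
| Saturday's | 25.0 | 0.4 |
| Saturday's | 40.0 | 1.0 |

(readings scatter by 0.3 percentage points)

- spring: change nothing and wait 20 h more
- noon: at 10 h raise the temperature by 25 K, then wait 20 h
- autumn: at 10 h take out 90 % of the target then present, then wait 20 h
- winter: at 10 h add partner, 100 % of the amount charged, then wait 20 h

- target, in percent of the starting material first charged, at 10 h
- which option adds most target ("none" when 2 percentage points or less is all one gets) (spring / noon / autumn / winter / none)
- target present, with what was taken out counted in, in percent of the starting material first charged, after autumn
- target present, with what was taken out counted in, in percent of the starting material first charged, after winter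

- what is taken out of target is counted as made
- the numbers in the tables scatter by 0.3 percentage points (one standard deviation)
- additions bring no volume worth counting

The first entry is the protic impurity. If it takes one starting material each, it claims at most 2.00 % of the charge. Each remaining mole is taken to need one partner, which defines the partner surplus, the partner charged less the starting material that the impurity leaves: 12.0 mM. Partner is more than that demand, so this reckoning does not read the stall as a shortage of partner.

The second entry is target. On Monday's run each hourly gain is 0.643 of the one before, a rough reading given the scatter of 0.3 percentage points. A geometric tail with that ratio ends at 26.9 %, and it stands at 26.6 % at 10 h. That leaves 0.28 points to come, less than the margin of 2 points.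

The last entry is the remainder, 71.1 % of the charge. On Saturday's run target reads 0 % at 12.0 min and 1.0 % at 40.0 min. That lag points to an intermediate on the way to target, and so to room for a branch. This reckoning books the remainder as lost irreversibly to an unseen product, a judgement that the readings do not prove. The books then close: autumn and winter reach about 26.9 %, and the best option is none.

The forecast, which saw the target stall “with most of the starting material left”, gave 26.1 %, winter, 40.8 % and 42.8 %.

The flask gives 27.5 % at 10 h, best option none, 28.5 % after autumn and 28.6 % after winter.

    starting material ⇌ open intermediate (K = 15.0, k = 0.0255 min⁻¹, Ea = 81.0 kJ mol⁻¹, ΔH = 11.0 kJ mol⁻¹)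
    partner → second intermediate (k = 1.14 min⁻¹, Ea = 86.0 kJ mol⁻¹)
    open intermediate + second intermediate → target (k = 0.268 L mol⁻¹ min⁻¹, Ea = 50.0 kJ mol⁻¹)
    starting material + second intermediate → side product (k = 0.862 L mol⁻¹ min⁻¹, Ea = 43.0 kJ mol⁻¹)
    starting material + protic impurity → quenched substrate (k = 5.01 L mol⁻¹ min⁻¹, Ea = 45.0 kJ mol⁻¹)
    (constants at 5 °C)

At 600 min the flask holds 69.3 % as side product. The simulated run without the step of starting material + second intermediate gives 95.4 % target against 27.5 %, so that step is the main reason for the missing target. In the flask the surplus reappears as second intermediate, 0.0120 M at 6000 min, level with the 12.0 mM from the charges. In the neighbour flask, the same recipe with 0.17 M of starting material, the extra charge outruns the surplus by 58.0 mM, and open intermediate plus starting material stand at 58.0 mM at 600 min, with target at 9.61 %.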